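**Assumption:** the target SMILES contains no stereocentre or double-bond geometry, so marchantin H is treated as achiral and no enantiocontrol is needed. All four benzene rings are purchased; only the 18-membered macrocycle is formed. Ring labels: A = guaiacol-type ring, B = para-phenylene, C = trioxygenated ring, D = meta-phenylene.

## Retrosynthetic overview

1. Target ⇐ triple O-demethylation of the trimethyl ether ⇐ hydrogenation of a macrocyclic stilbene.
2. The 18-membered ring is closed last, at the A–CH=CH–D bond, by intramolecular McMurry coupling of an acyclic dialdehyde (from a dinitrile).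
3. The B–CH2CH2–C bibenzyl comes from hydroboration/B-alkyl Suzuki coupling of a C–O–D styrene with an A–O–B aryl bromide.
4. A–O–B ether: Chan–Lam coupling of isovanillonitrile with 4-bromophenylboronic acid. C–O–D ether: SNAr of 2-fluoro-3,4-dimethoxybenzaldehyde with 3-hydroxybenzonitrile.
5. Nitriles serve as masked aldehydes that tolerate the ylide, 9-BBN and Pd steps.

## Route

**Step 1**
Reactants: 1 (3-hydroxy-4-methoxybenzonitrile), 2 (4-bromophenylboronic acid)
Product: 3, 3-(4-bromophenoxy)-4-methoxybenzonitrile
Conditions: Cu(OAc)2 (1 equiv), pyridine, 4 Å MS, CH2Cl2, air, rt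
Reagents that add atoms: none beyond reactant 2 (OB(O)c1ccc(Br)cc1), which delivers the 4-bromophenyl group
Why: Chan–Lam–Evans O-arylation occurs at the C–B bond only, so the aryl bromide is kept for step 4.

**Step 2**
Reactants: 4 (2-fluoro-3,4-dimethoxybenzaldehyde), 5 (3-hydroxybenzonitrile)
Product: 6, 3-(6-formyl-2,3-dimethoxyphenoxy)benzonitrile
Conditions: K2CO3, DMF, 120 °C
Reagents that add atoms: none beyond reactants
Why: SNAr; the ortho-formyl group activates the C–F bond toward the phenoxide and places the ether oxygen between the CHO and the two OMe groups, as ring C requires.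

**Step 3**
Reactants: 6
Product: 7, 3-(6-ethenyl-2,3-dimethoxyphenoxy)benzonitrile
Conditions: Ph3PCH3Br, KOtBu, THF, 0 °C → rt
Reagents that add atoms: methyltriphenylphosphonium bromide, C[P+](c1ccccc1)(c1ccccc1)c1ccccc1.[Br-] (supplies the =CH2 carbon)
Why: Wittig methylenation; the aldehyde reacts far faster than the aryl nitrile with about 1.1 equiv of ylide.

**Step 4**
Reactants: 7 (1.2 equiv), 3
Product: 8, 3-[4-[2-[2-(3-cyanophenoxy)-3,4-dimethoxyphenyl]ethyl]phenoxy]-4-methoxybenzonitrile
Conditions: 9-BBN, THF, 0 °C → rt; then 3, Pd(dppf)Cl2 (5 mol %), aq K3PO4, THF/DMF, 65 °C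
Reagents that add atoms: none (9-BBN contributes H only; boron and bromine are lost)
Why: anti-Markovnikov hydroboration of the styrene followed by B-alkyl Suzuki–Miyaura coupling gives the saturated Ar–CH2CH2–Ar link directly; nitriles tolerate both stages.

**Step 5**
Reactants: 8
Product: 9, 3-[4-[2-[2-(3-formylphenoxy)-3,4-dimethoxyphenyl]ethyl]phenoxy]-4-methoxybenzaldehyde
Conditions: DIBAL-H (3 equiv), CH2Cl2, −78 → 0 °C; then 1 M HCl, rt
Reagents that add atoms: water, O (both aldehyde oxygens come from hydrolysis of the aluminium iminates)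
Why: partial reduction of aryl nitriles stops at the iminate, which hydrolyses to the aldehyde; aryl methyl ethers and diaryl ethers are inert at low temperature.

**Step 6**
Reactants: 9
Product: 10, macrocyclic stilbene (trimethyl ether of 18-membered dehydro-marchantin H with A–CH=CH–D; E/Z mixture, geometry inconsequential)
Conditions: TiCl4, Zn, pyridine, THF, reflux; syringe-pump addition of 9 (final about 2 mM)
Reagents that add atoms: none
Why: intramolecular McMurry reductive carbonyl coupling under high dilution closes the 18-membered ring; no stereocentre is created.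

**Step 7**
Reactants: 10
Product: 11, marchantin H tri-O-methyl ether
Conditions: H2 (1 atm), 10% Pd/C, EtOAc, rt
Reagents that add atoms: none (H only)
Why: catalytic hydrogenation saturates both stilbene isomers to the same bibenzyl without hydrogenolysis of aryl ethers.

**Step 8**
Reactants: 11
Product: 12, marchantin H
Conditions: BBr3 (6–8 equiv), CH2Cl2, −78 °C → rt; MeOH/H2O quench
Reagents that add atoms: none (methyls removed; phenolic oxygens retained)
Why: Lewis-acid ether cleavage removes the three aryl methyl ethers while leaving the two diaryl ether bridges intact.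

## Compound list

1 | 3-hydroxy-4-methoxybenzonitrile | COc1ccc(C#N)cc1O | starting material
2 | 4-bromophenylboronic acid | OB(O)c1ccc(Br)cc1 | starting material
3 | 3-(4-bromophenoxy)-4-methoxybenzonitrile | COc1ccc(C#N)cc1Oc1ccc(Br)cc1 | intermediate
4 | 2-fluoro-3,4-dimethoxybenzaldehyde | COc1ccc(C=O)c(F)c1OC | starting material
5 | 3-hydroxybenzonitrile | Oc1cccc(C#N)c1 | starting material
6 | 3-(6-formyl-2,3-dimethoxyphenoxy)benzonitrile | COc1ccc(C=O)c(Oc2cccc(C#N)c2)c1OC | intermediate
7 | 3-(6-ethenyl-2,3-dimethoxyphenoxy)benzonitrile | COc1ccc(C=C)c(Oc2cccc(C#N)c2)c1OC | intermediate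
8 | 3-[4-[2-[2-(3-cyanophenoxy)-3,4-dimethoxyphenyl]ethyl]phenoxy]-4-methoxybenzonitrile | COc1ccc(CCc2ccc(Oc3cc(C#N)ccc3OC)cc2)c(Oc2cccc(C#N)c2)c1OC | intermediate
9 | 3-[4-[2-[2-(3-formylphenoxy)-3,4-dimethoxyphenyl]ethyl]phenoxy]-4-methoxybenzaldehyde | COc1ccc(CCc2ccc(Oc3cc(C=O)ccc3OC)cc2)c(Oc2cccc(C=O)c2)c1OC | intermediate
10 | macrocyclic stilbene, tri-O-methyl dehydro-marchantin H (E/Z) | COc1ccc2cc1Oc1ccc(cc1)CCc1ccc(OC)c(OC)c1Oc1cccc(c1)C=C2 | intermediate
11 | marchantin H tri-O-methyl ether | COc1ccc2cc1Oc1ccc(cc1)CCc1ccc(OC)c(OC)c1Oc1cccc(c1)CC2 | intermediate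
12 | marchantin H | Oc1ccc2cc1Oc1ccc(cc1)CCc1ccc(O)c(O)c1Oc1cccc(c1)CC2 | target

## Summary

Total steps: 8. Longest linear sequence: 7 (steps 2 → 3 → 4 → 5 → 6 → 7 → 8); step 1 is the convergent branch.

Three steps most likely to fail, each with a fallback:

1. **Step 6, McMurry macrocyclization** (oligomerization, strain in the 18-membered ring). Fallback: doubly methylenate dialdehyde 9 to the bis-styrene and close the ring by ring-closing metathesis (Grubbs II, high dilution) to the same stilbene 10.
2. **Step 2, SNAr on an electron-rich, hindered fluoroarene** (slow or incomplete substitution). Fallback: reverse the roles and use a copper-catalysed Ullmann coupling of 2-hydroxy-3,4-dimethoxybenzaldehyde with 3-iodobenzonitrile (CuI/picolinic acid, K3PO4, DMSO) to give 6.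
3. **Step 4, hydroboration/B-alkyl Suzuki** (protodeboronation, partial nitrile reduction by 9-BBN). Fallback: build the bibenzyl by olefination instead. Reduce 6 with NaBH4, convert to the benzylphosphonium salt with PPh3·HBr, run a Wittig reaction with 3-(4-formylphenoxy)-4-methoxybenzonitrile (from 1 and 4-fluorobenzaldehyde by SNAr), then hydrogenate the stilbene to 8.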